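**Plan**

1. Numbering used here: seven-membered ring C1 (CH–OAng beside the ring-fusion CH), C2 (CH2), C3/C4 (epoxide C–CH3 and CH), C5 (CH–OAng), C6 (C–CH3), C7 (CH); five-membered ring C6, C7, C8 (C(OH)iPr), C9, C10 (CHOH).
2. Retrosynthesis: cut both angelates and the C10 silyl ether, take the epoxide back to the C3=C4 allylic alcohol and that to a C5 ketone with an exocyclic CH2 on C3. Then cut C1–C2 and C3–C4 in one operation (de Mayo photocycloaddition/retro-aldol), leaving allene and the enol silyl ether of a cis-bicyclo[3.3.0]octane 1,3-dione.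
3. Enabling feature: the oxygens on C1 and C5 are 1,5-related across C2–C3(CH3)–C4 and the 5/7 fusion (C6 methyl, C7 H) is cis. The seven-membered ring is therefore the 1,5-dione obtained when two carbons are inserted, via a temporary cyclobutane, into the C1–C4 bond of a cis-fused cyclopentane-1,3-dione.
4. Forward order: the cyclopentane C6–C10 is built on (S)-4-silyloxycyclopentenone, the dione ring (C1, C4, C5, C6, C7) is closed by aldol/oxidation, allene expands it to the seven-membered ring, and epoxide and esters come last.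
5. Stereochemistry: C10 from the starting material; C6 by cuprate addition anti to OTBS; C7 and C8 by substrate-controlled aldol and organocerium additions; C1 by hydride delivery from the C8 hydroxyl; C5 by Felkin-type Luche reduction; C3/C4 by vanadium epoxidation directed by the C5 hydroxyl.

Key step: step 12

Remark: (S)-4-(tert-butyldimethylsilyloxy)cyclopent-2-en-1-one is taken as a commercial starting material; should the regioisomeric enol silyl ether form in step 11, it leads to the same dione 21.

**Route**

Step 1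
Reactants: 1 (S)-4-(tert-butyldimethylsilyloxy)cyclopent-2-en-1-one; 2 methylmagnesium bromide
Product: 3 trans-4-(tert-butyldimethylsilyloxy)-3-methyl-1-(trimethylsilyloxy)cyclopent-1-ene
Conditions: MeMgBr, CuBr·SMe2 (10 mol %), TMSCl, HMPA, THF, −78 °C
Reagents that add atoms: methylmagnesium bromide (2), C[Mg]Br; chlorotrimethylsilane, C[Si](C)(C)Cl
Why: Copper-catalysed conjugate addition with in situ silyl trapping of the enolate; methyl should enter anti to the silyloxy group, and this stereocenter is removed again in step 2.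

Step 2
Reactants: 3 trans-4-(tert-butyldimethylsilyloxy)-3-methyl-1-(trimethylsilyloxy)cyclopent-1-ene
Product: 4 (S)-4-(tert-butyldimethylsilyloxy)-3-methylcyclopent-2-en-1-one
Conditions: Pd(OAc)2 (10 mol %), O2 (1 atm), DMSO, rt
Reagents that add atoms: none
Why: Saegusa–Ito dehydrosilylation (catalytic variant with O2) should regenerate the enone regiospecifically from the silyl enol ether, now with the β-methyl group; the silyloxy stereocenter is untouched.

Step 3
Reactants: 4 (S)-4-(tert-butyldimethylsilyloxy)-3-methylcyclopent-2-en-1-one; 5 vinylmagnesium bromide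
Product: 6 4-(tert-butyldimethylsilyloxy)-3-methyl-1-(trimethylsilyloxy)-3-vinylcyclopent-1-ene (methyl cis to OTBS)
Conditions: CH2=CHMgBr, CuBr·SMe2 (20 mol %), TMSCl, HMPA, THF, −78 to −40 °C
Reagents that add atoms: vinylmagnesium bromide (5), C=C[Mg]Br; chlorotrimethylsilane, C[Si](C)(C)Cl
Why: A second copper-catalysed, TMSCl-accelerated conjugate addition should build the quaternary carbon C6: vinyl enters anti to the adjacent OTBS group, so methyl ends up cis to it, and the enolate is trapped regiospecifically as its silyl enol ether.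

Step 4
Reactants: 6 4-(tert-butyldimethylsilyloxy)-3-methyl-1-(trimethylsilyloxy)-3-vinylcyclopent-1-ene; 7 acetaldehyde
Product: 8 4-(tert-butyldimethylsilyloxy)-3-methyl-2-[1-(trimethylsilyloxy)ethyl]-3-vinylcyclopentan-1-one (side chain cis to vinyl; both carbinol epimers)
Conditions: MeCHO, Tf2NH (2 mol %), CH2Cl2, −78 °C
Reagents that add atoms: acetaldehyde (7), CC=O
Why: Mukaiyama aldol addition under TMSNTf2 catalysis with silyl transfer to the aldolate; the aldehyde should approach C7 on the face opposite the C6 methyl and the 1,3-related OTBS group, and the carbinol epimers converge in step 6.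

Step 5
Reactants: 8 4-(tert-butyldimethylsilyloxy)-3-methyl-2-[1-(trimethylsilyloxy)ethyl]-3-vinylcyclopentan-1-one; 9 isopropylmagnesium chloride
Product: 11 4-(tert-butyldimethylsilyloxy)-2-(1-hydroxyethyl)-1-isopropyl-3-methyl-3-vinylcyclopentan-1-ol (isopropyl trans to the side chain), via silyl ether carbinol 10 (not isolated)
Conditions: iPrMgCl, CeCl3, THF, −78 °C; aq NH4Cl; then citric acid, MeOH, 0 °C
Reagents that add atoms: isopropylmagnesium chloride (9), CC(C)[Mg]Cl
Why: Organocerium (Imamoto) addition to the enolisable ketone; isopropyl should add trans to the bulky α-(1-silyloxyethyl) group, as in additions to 2-substituted cyclopentanones, placing the C8 hydroxyl cis to the side chain, and mild acid then cleaves the secondary TMS ether.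

Step 6
Reactants: 11 4-(tert-butyldimethylsilyloxy)-2-(1-hydroxyethyl)-1-isopropyl-3-methyl-3-vinylcyclopentan-1-ol
Product: 12 1-[3-(tert-butyldimethylsilyloxy)-5-hydroxy-5-isopropyl-2-methyl-2-vinylcyclopentyl]ethan-1-one
Conditions: Dess–Martin periodinane, NaHCO3, CH2Cl2, 0 °C to rt
Reagents that add atoms: none
Why: Dess–Martin oxidation should convert only the secondary alcohol into the methyl ketone, since the tertiary alcohol cannot be oxidised.

Step 7
Reactants: 12 1-[3-(tert-butyldimethylsilyloxy)-5-hydroxy-5-isopropyl-2-methyl-2-vinylcyclopentyl]ethan-1-one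
Product: 13 the tertiary O-trimethylsilyl ether of 12
Conditions: 1-(trimethylsilyl)imidazole, CH2Cl2, rt to 40 °C
Reagents that add atoms: 1-(trimethylsilyl)imidazole, C[Si](C)(C)n1ccnc1
Why: Silylation of the tertiary alcohol with a neutral silyl donor blocks retro-aldol cleavage of the β-hydroxy ketone in the basic step 9 without enolising the ketone.

Step 8
Reactants: 13 the tertiary O-trimethylsilyl ether of 12
Product: 14 2-acetyl-5-(tert-butyldimethylsilyloxy)-3-isopropyl-1-methyl-3-(trimethylsilyloxy)cyclopentane-1-carbaldehyde (acetyl cis to CHO)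
Conditions: O3, CH2Cl2, −78 °C; then PPh3
Reagents that add atoms: ozone, [O-][O+]=O
Why: Ozonolysis with reductive work-up should cleave the only C=C bond to give the neopentyl, non-enolisable aldehyde (C5).

Step 9
Reactants: 14 2-acetyl-5-(tert-butyldimethylsilyloxy)-3-isopropyl-1-methyl-3-(trimethylsilyloxy)cyclopentane-1-carbaldehyde
Product: 15 cis-bicyclo[3.3.0]octane β-ketol (C1 ketone; C5 carbinol as both epimers; C8 OTMS; C10 OTBS)
Conditions: LiN(SiMe3)2, THF, −78 to −40 °C; aq NH4Cl
Reagents that add atoms: none
Why: Intramolecular aldol addition: the kinetic lithium enolate of the methyl ketone (C4) should add to the cis-disposed aldehyde and close the second five-membered ring cis-fused, as in the cyclisation of 1,4-keto aldehydes to 3-hydroxycyclopentanones; low temperature without a proton source avoids dehydration.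

Step 10
Reactants: 15 cis-bicyclo[3.3.0]octane β-ketol
Product: 16 cis-bicyclo[3.3.0]octane-1,5-dione (target numbering; C8 OTMS; C10 OTBS)
Conditions: Dess–Martin periodinane, NaHCO3, CH2Cl2, rt
Reagents that add atoms: none
Why: Dess–Martin oxidation of a β-ketol is a standard entry to cyclic 1,3-diones and makes both carbinol epimers converge.

Step 11
Reactants: 16 cis-bicyclo[3.3.0]octane-1,5-dione
Product: 17 C1-O-trimethylsilyl enol ether of 16 (C1=C4 enol ether; C5 ketone)
Conditions: TMSOTf, Et3N, CH2Cl2, −78 °C
Reagents that add atoms: trimethylsilyl triflate, C[Si](C)(C)OS(=O)(=O)C(F)(F)F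
Why: O-silylation of the 1,3-dione is expected on the less encumbered oxygen, the one flanked by the ring-fusion CH and not by the quaternary carbon, as in vinylogous ester formation from 4,4-disubstituted cyclic 1,3-diones.

Step 12
Reactants: 17 C1-O-trimethylsilyl enol ether of 16; 18 allene
Product: 21 cis-fused 3-methylene-bicyclo[5.3.0]decane-1,5-dione (C8 OH; C10 OTBS), via cyclobutane photoadduct 19 (not isolated), via cyclobutanol 20 (not isolated)
Conditions: allene (excess), hν (medium-pressure Hg lamp, Pyrex, λ > 290 nm), CH2Cl2, −78 °C; then TBAF, AcOH, THF, −40 to 0 °C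
Reagents that add atoms: allene (18), C=C=C
Why: De Mayo sequence: the n→π* excited, intersystem-crossed triplet of the 3-silyloxy enone adds allene through a triplet 1,4-biradical to give the cyclobutane 19, and fluoride then unmasks the cyclobutanol 20, whose strained β-hydroxy ketone undergoes retro-aldol cleavage of the bond shared by the five- and four-membered rings (the former C1–C4 bond). The closest known reaction types are the de Mayo reaction of 1,3-dione enol derivatives and the enone–allene [2+2] photocycloaddition. The four-membered ring closes by recombination of the biradical after spin inversion, and the seven-membered ring is not closed by a cyclisation but arises by ring expansion when the 5/4 fusion bond breaks, so the cis fusion at C6/C7 is carried over unchanged from 17. No new stereocenter survives: the two cyclobutane stereocenters (allene adds on the convex face, cis to the C6 methyl and C7 H) become the C1 carbonyl and the C4 methylene of 21. The selectivity needed is head-to-head regiochemistry (central allene carbon to the α-carbon C4, terminal CH2 to the silyloxy carbon C1); it is secured by the fully substituted, silyloxy-bearing C1, which leaves the unhindered C4 to bond first to the central allene carbon so that an allyl and an α-silyloxy radical result, as in the enone–allene additions that give β,γ-unsaturated ketones. Cold, acetic acid-buffered fluoride should keep the exocyclic alkene out of conjugation until step 14.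

Step 13
Reactants: 21 cis-fused 3-methylene-bicyclo[5.3.0]decane-1,5-dione
Product: 22 C1 alcohol of 21 (C1 OH cis to the C7 H and anti to the C8 OH; C5 ketone retained)
Conditions: Me4NBH(OAc)3, MeCN/AcOH, −30 °C
Reagents that add atoms: none
Why: Evans–Saksena directed reduction: the tertiary C8 hydroxyl exchanges onto boron and should deliver hydride to the lower (concave) face of the C1 ketone, giving the 1,3-anti diol, while the C5 ketone has no free β-hydroxyl and is not reduced.

Step 14
Reactants: 22 C1 alcohol of 21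
Product: 23 conjugated enone (C5 ketone; C3=C4; C3 methyl; C1 and C8 OH; C10 OTBS)
Conditions: DBU (20 mol %), CH2Cl2, rt
Reagents that add atoms: none
Why: Base-mediated isomerisation of the β,γ-unsaturated ketone into conjugation via the dienolate; only C4 is acidic on the C5 ketone (C6 is quaternary), so the alkene moves to C3=C4 and the exocyclic CH2 becomes the C3 methyl group.

Step 15
Reactants: 23 conjugated enone
Product: 24 allylic alcohol (C5 OH trans to the C6 methyl)
Conditions: NaBH4, CeCl3·7H2O, MeOH, −78 °C
Reagents that add atoms: none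
Why: Luche 1,2-reduction; Felkin–Anh-type attack anti to the larger, silyloxy-bearing ring carbon C10 on the quaternary α-carbon should bring hydride in from the face of the angular methyl and place the C5 hydroxyl trans to it.

Step 16
Reactants: 24 allylic alcohol
Product: 25 cis-epoxy alcohol (C3–C4 epoxide on the face of the C5 OH)
Conditions: VO(acac)2 (5 mol %), t-BuOOH, CH2Cl2, 0 °C to rt
Reagents that add atoms: tert-butyl hydroperoxide, CC(C)(C)OO
Why: Vanadium-catalysed hydroxyl-directed epoxidation: the allylic C5 vanadate should deliver oxygen to its own face, giving the cis-epoxy alcohol as with cyclohept-2-enol, while the homoallylic C1 hydroxyl on the other face reacts much more slowly.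

Step 17
Reactants: 25 cis-epoxy alcohol; 26 angelic acid
Product: 27 C1,C5-bis-angelate (C8 OH free; C10 OTBS)
Conditions: angelic acid, 2,4,6-trichlorobenzoyl chloride, Et3N, toluene, rt; then 25, 80 °C
Reagents that add atoms: angelic acid (26), C/C=C(/C)C(=O)O
Why: Yamaguchi-type esterification with the preformed mixed anhydride and no DMAP should acylate both secondary alcohols while keeping the Z-geometry of the angelate; the tertiary alcohol does not react and a cis-epoxy alcohol cannot undergo Payne rearrangement.

Step 18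
Reactants: 27 C1,C5-bis-angelate
Product: 28 CNP0265715.3 (1S,3S,4R,5R,6S,7S,8R,10S in the numbering above)
Conditions: HF·pyridine, pyridine, THF, 0 °C to rt
Reagents that add atoms: none
Why: Pyridine-buffered fluoride cleavage of the secondary TBS ether should free the C10 hydroxyl without opening the epoxide or isomerising the angelates.

**Compound list**

1 | (S)-4-(tert-butyldimethylsilyloxy)cyclopent-2-en-1-one | O=C1C[C@H](O[Si](C)(C)C(C)(C)C)C=C1 | starting material
2 | methylmagnesium bromide | C[Mg]Br | starting material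
3 | trans-4-(tert-butyldimethylsilyloxy)-3-methyl-1-(trimethylsilyloxy)cyclopent-1-ene | C[Si](C)(C)OC1=C[C@H](C)[C@@H](O[Si](C)(C)C(C)(C)C)C1 | intermediate
4 | (S)-4-(tert-butyldimethylsilyloxy)-3-methylcyclopent-2-en-1-one | O=C1C[C@H](O[Si](C)(C)C(C)(C)C)C(C)=C1 | intermediate
5 | vinylmagnesium bromide | C=C[Mg]Br | starting material
6 | 4-(tert-butyldimethylsilyloxy)-3-methyl-1-(trimethylsilyloxy)-3-vinylcyclopent-1-ene, methyl cis to OTBS | C[Si](C)(C)OC1=C[C@](C)(C=C)[C@@H](O[Si](C)(C)C(C)(C)C)C1 | intermediate
7 | acetaldehyde | CC=O | starting material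
8 | 4-(tert-butyldimethylsilyloxy)-3-methyl-2-[1-(trimethylsilyloxy)ethyl]-3-vinylcyclopentan-1-one, side chain cis to vinyl, carbinol epimers | CC(O[Si](C)(C)C)[C@H]1C(=O)C[C@H](O[Si](C)(C)C(C)(C)C)[C@@]1(C)C=C | intermediate
9 | isopropylmagnesium chloride | CC(C)[Mg]Cl | starting material
10 | 4-(tert-butyldimethylsilyloxy)-1-isopropyl-3-methyl-2-[1-(trimethylsilyloxy)ethyl]-3-vinylcyclopentan-1-ol, isopropyl trans to the side chain | CC(O[Si](C)(C)C)[C@H]1[C@](O)(C(C)C)C[C@H](O[Si](C)(C)C(C)(C)C)[C@@]1(C)C=C | intermediate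
11 | 4-(tert-butyldimethylsilyloxy)-2-(1-hydroxyethyl)-1-isopropyl-3-methyl-3-vinylcyclopentan-1-ol | CC(O)[C@H]1[C@](O)(C(C)C)C[C@H](O[Si](C)(C)C(C)(C)C)[C@@]1(C)C=C | intermediate
12 | 1-[3-(tert-butyldimethylsilyloxy)-5-hydroxy-5-isopropyl-2-methyl-2-vinylcyclopentyl]ethan-1-one | CC(=O)[C@H]1[C@](O)(C(C)C)C[C@H](O[Si](C)(C)C(C)(C)C)[C@@]1(C)C=C | intermediate
13 | tertiary O-trimethylsilyl ether of 12 | CC(=O)[C@H]1[C@](O[Si](C)(C)C)(C(C)C)C[C@H](O[Si](C)(C)C(C)(C)C)[C@@]1(C)C=C | intermediate
14 | 2-acetyl-5-(tert-butyldimethylsilyloxy)-3-isopropyl-1-methyl-3-(trimethylsilyloxy)cyclopentane-1-carbaldehyde, acetyl cis to CHO | CC(=O)[C@H]1[C@](O[Si](C)(C)C)(C(C)C)C[C@H](O[Si](C)(C)C(C)(C)C)[C@@]1(C)C=O | intermediate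
15 | cis-bicyclo[3.3.0]octane β-ketol (C1 ketone, C5 carbinol epimers, C8 OTMS, C10 OTBS) | O=C1CC(O)[C@]2(C)[C@@H](O[Si](C)(C)C(C)(C)C)C[C@@](O[Si](C)(C)C)(C(C)C)[C@H]12 | intermediate
16 | cis-bicyclo[3.3.0]octane-1,5-dione (C8 OTMS, C10 OTBS) | O=C1CC(=O)[C@]2(C)[C@@H](O[Si](C)(C)C(C)(C)C)C[C@@](O[Si](C)(C)C)(C(C)C)[C@H]12 | intermediate
17 | C1-O-trimethylsilyl enol ether of 16 (C5 ketone) | C[Si](C)(C)OC1=CC(=O)[C@]2(C)[C@@H](O[Si](C)(C)C(C)(C)C)C[C@@](O[Si](C)(C)C)(C(C)C)[C@H]12 | intermediate
18 | allene (propadiene) | C=C=C | starting material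
19 | cyclobutane photoadduct (methylenecyclobutane fused at C1–C4 on the convex face) | C[Si](C)(C)O[C@]12CC(=C)[C@H]1C(=O)[C@]3(C)[C@@H](O[Si](C)(C)C(C)(C)C)C[C@@](O[Si](C)(C)C)(C(C)C)[C@H]23 | intermediate
20 | cyclobutanol (both TMS groups removed) | O[C@]12CC(=C)[C@H]1C(=O)[C@]3(C)[C@@H](O[Si](C)(C)C(C)(C)C)C[C@@](O)(C(C)C)[C@H]23 | intermediate
21 | cis-fused 3-methylene-bicyclo[5.3.0]decane-1,5-dione (C8 OH, C10 OTBS) | O=C1CC(=C)CC(=O)[C@]2(C)[C@@H](O[Si](C)(C)C(C)(C)C)C[C@@](O)(C(C)C)[C@H]12 | intermediate
22 | C1 alcohol of 21 (OH cis to C7 H), C5 ketone | O[C@H]1CC(=C)CC(=O)[C@@]2(C)[C@@H]1[C@](O)(C(C)C)C[C@@H]2O[Si](C)(C)C(C)(C)C | intermediate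
23 | conjugated enone (C5 ketone, C3=C4, C3 methyl) | O[C@H]1CC(C)=CC(=O)[C@@]2(C)[C@@H]1[C@](O)(C(C)C)C[C@@H]2O[Si](C)(C)C(C)(C)C | intermediate
24 | allylic alcohol (C5 OH trans to C6 methyl) | O[C@H]1CC(C)=C[C@H](O)[C@@]2(C)[C@@H]1[C@](O)(C(C)C)C[C@@H]2O[Si](C)(C)C(C)(C)C | intermediate
25 | cis-epoxy alcohol (C3–C4 epoxide cis to C5 OH) | O[C@H]1C[C@]2(C)O[C@@H]2[C@H](O)[C@@]2(C)[C@@H]1[C@](O)(C(C)C)C[C@@H]2O[Si](C)(C)C(C)(C)C | intermediate
26 | angelic acid, (Z)-2-methylbut-2-enoic acid | C/C=C(/C)C(=O)O | starting material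
27 | C1,C5-bis-angelate, C10 TBS ether | C/C=C(/C)C(=O)O[C@H]1C[C@]2(C)O[C@@H]2[C@H](OC(=O)/C(C)=C\C)[C@@]2(C)[C@@H]1[C@](O)(C(C)C)C[C@@H]2O[Si](C)(C)C(C)(C)C | intermediate
28 | CNP0265715.3 | C/C=C(/C)C(=O)O[C@H]1C[C@]2(C)O[C@@H]2[C@H](OC(=O)/C(C)=C\C)[C@@]2(C)[C@@H]1[C@](O)(C(C)C)C[C@@H]2O | target

**Count and risks**

Total step count: 18. Longest linear sequence: 18 steps (from 1).

Steps most likely to fail:

Step 12. What may go wrong: the exocyclic double bond migrates into conjugation during fragmentation (giving an acidic vinylogous 1,3-dione), the ring-fusion CH next to the new C1 ketone epimerises, or the β,γ-unsaturated ketone undergoes secondary photoreaction. Fallback, setting out from 17: the irradiation is stopped at the cyclobutane 19, which is isolated and hydrogenated (H2, Pd/C, EtOAc) to the methylcyclobutane F1. TBAF/AcOH then gives the saturated 3-methyl dione F2, which has no alkene to migrate, and Evans–Saksena reduction gives the hydroxy ketone F3. The C3=C4 bond is put back by Saegusa–Ito oxidation: LiN(SiMe3)2/TMSCl gives the silyl enol ether F4 (the C5 ketone can enolise only towards C4), and Pd(OAc)2/O2 in DMSO followed by citric acid/MeOH comes back to the route at 23.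

Step 15. What may go wrong: poor facial selectivity, with hydride approaching anti to the angular methyl and giving the C5 epimer.

Step 9. What may go wrong: the 5-(enolendo) aldol closure is slow and the β-ketol dehydrates to the cyclopentenone. Fallback, setting out from 14: Pinnick oxidation (NaClO2, NaH2PO4, 2-methyl-2-butene, t-BuOH/H2O) gives the acid F5 and TMSCHN2 gives the methyl ester F6. Intramolecular Claisen condensation (KOt-Bu, THF), as in the classical preparation of cyclopentane-1,3-diones from 4-oxo esters, then comes back to the route at 16 without passing through 15.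

Further compounds
F1 | step 12 | hydrogenated photoadduct (methylcyclobutane, methyl epimers) | C[Si](C)(C)O[C@]12CC(C)[C@H]1C(=O)[C@]3(C)[C@@H](O[Si](C)(C)C(C)(C)C)C[C@@](O[Si](C)(C)C)(C(C)C)[C@H]23
F2 | step 12 | cis-fused 3-methyl-bicyclo[5.3.0]decane-1,5-dione (C8 OH, C10 OTBS, methyl epimers) | O=C1CC(C)CC(=O)[C@]2(C)[C@@H](O[Si](C)(C)C(C)(C)C)C[C@@](O)(C(C)C)[C@H]12
F3 | step 12 | C1 alcohol of F2 (OH cis to C7 H), C5 ketone | O[C@H]1CC(C)CC(=O)[C@@]2(C)[C@@H]1[C@](O)(C(C)C)C[C@@H]2O[Si](C)(C)C(C)(C)C
F4 | step 12 | C5 silyl enol ether (C4=C5) of F3 with C1 and C8 O-TMS | C[Si](C)(C)O[C@H]1CC(C)C=C(O[Si](C)(C)C)[C@@]2(C)[C@@H]1[C@](O[Si](C)(C)C)(C(C)C)C[C@@H]2O[Si](C)(C)C(C)(C)C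
F5 | step 9 | 2-acetyl-5-(tert-butyldimethylsilyloxy)-3-isopropyl-1-methyl-3-(trimethylsilyloxy)cyclopentane-1-carboxylic acid | CC(=O)[C@H]1[C@](O[Si](C)(C)C)(C(C)C)C[C@H](O[Si](C)(C)C(C)(C)C)[C@@]1(C)C(=O)O
F6 | step 9 | methyl ester of F5 | CC(=O)[C@H]1[C@](O[Si](C)(C)C)(C(C)C)C[C@H](O[Si](C)(C)C(C)(C)C)[C@@]1(C)C(=O)OC
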